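**Plan**
- Retrosynthesis: remove the three MOM ethers and a C2 silyl group, then cut ring C at C3–C4 and O1–C2 in one operation. This gives a ring A salicylaldehyde (formyl carbon = C4, phenol oxygen = O1) and a ring B aryl(trimethylsilyl)alkyne (alkyne carbons = C2 and C3).
- Enabling feature: in ring C the C4 carbonyl and O1 sit on adjacent ring A carbons (C4a, C8a), and C2–C3 is a two-carbon unit carrying ring B at C3. An ortho-hydroxybenzaldehyde plus an alkyne therefore maps onto the pyranone.
- Ring A: resorcinol is bis-MOM protected, prenylated between the two ethers, then hydroxylated para to the prenyl group via C–H borylation. The resulting symmetric phenol can be ortho-formylated in only one way, which fixes the prenyl group at C6.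
- Ring B: 3,4-dihydrocoumarin is opened with MeMgBr, brominated para to the phenol, MOM protected and coupled with trimethylsilylacetylene.
- Forward order: rings A and B come from the aromatic starting materials, ring C is the only ring closed (step 9), then C2 protodesilylation and MOM removal.
- Stereochemistry: the target has no stereocentre and no stereogenic alkene, so nothing has to be controlled.

Key step: step 9

Remark: discrete stoichiometric intermediates formed in the flask are numbered; catalyst-bound species are described only in the Why lines.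

**Step 1**
Reactants: 1 resorcinol
Product: 2 1,3-bis(methoxymethoxy)benzene
Conditions: MOMCl (2.5 equiv), i-Pr2NEt (3 equiv), CH2Cl2, 0 °C → rt
Reagents that add atoms: chloromethyl methyl ether, COCCl
Why: O-alkylation of both phenols by the reactive α-chloro ether (MOM protection) installs the two acetal groups that direct the metalation in step 2.

**Step 2**
Reactants: 2 1,3-bis(methoxymethoxy)benzene; 3 prenyl bromide (1-bromo-3-methylbut-2-ene)
Product: 5 1,3-bis(methoxymethoxy)-2-(3-methylbut-2-en-1-yl)benzene, via 2,6-bis(methoxymethoxy)phenyllithium 4 (not isolated)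
Conditions: n-BuLi (1.1 equiv), THF, 0 °C; then 3, −78 °C → rt
Reagents that add atoms: n-butyllithium, [Li]CCCC (supplies only the lithium of 4; none of its atoms remain in 5)
Why: Directed ortho-metalation removes the proton flanked by both MOM ethers through double lithium–oxygen chelation, and the aryllithium is alkylated at the primary carbon of the allylic bromide (SN2).

**Step 3**
Reactants: 5 1,3-bis(methoxymethoxy)-2-(3-methylbut-2-en-1-yl)benzene
Product: 7 3,5-bis(methoxymethoxy)-4-(3-methylbut-2-en-1-yl)phenol, via aryl pinacol boronate 6 (not isolated)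
Conditions: [Ir(OMe)(cod)]2 (1.5 mol %), 4,4'-di-tert-butyl-2,2'-bipyridine (3 mol %), B2pin2 (1.0 equiv), hexane, 50 °C; volatiles removed; then 30% aq. H2O2, NaOH, THF, 0 °C
Reagents that add atoms: bis(pinacolato)diboron, CC1(C)OB(OC1(C)C)B1OC(C)(C)C(C)(C)O1 (boryl group of 6 only); hydrogen peroxide, OO (phenol oxygen of 7)
Why: Iridium-catalysed aromatic C–H borylation is sterically controlled and C5 is the only ring C–H without an ortho substituent, and the boronate is then oxidised by basic peroxide (aryl migration from boron to oxygen), which does not epoxidise an unactivated trisubstituted alkene.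

**Step 4**
Reactants: 7 3,5-bis(methoxymethoxy)-4-(3-methylbut-2-en-1-yl)phenol
Product: 9 6-hydroxy-2,4-bis(methoxymethoxy)-3-(3-methylbut-2-en-1-yl)benzaldehyde, via salicyl alcohol 8 (not isolated)
Conditions: MgCl2 (anhydrous, 2 equiv), Et3N (4 equiv), (CH2O)n (6 equiv), MeCN, reflux; cold aq. NH4Cl work-up
Reagents that add atoms: paraformaldehyde (as formaldehyde), C=O
Why: In this magnesium-mediated ortho-formylation (Casnati–Skattebøl reaction) the magnesium phenolate delivers formaldehyde to the ortho carbon and a second formaldehyde oxidises the salicyl alcohol by hydride transfer; the two ortho positions are equivalent and the para position is blocked, so a single aldehyde must result.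

**Step 5**
Reactants: 10 3,4-dihydrocoumarin
Product: 12 2-(3-hydroxy-3-methylbutyl)phenol, via 4-(2-hydroxyphenyl)butan-2-one 11 (not isolated)
Conditions: MeMgBr (3 equiv), THF, 0 °C → rt; aq. NH4Cl
Reagents that add atoms: methylmagnesium bromide, C[Mg]Br
Why: Double Grignard addition to the aryl ester opens the lactone to the methyl ketone (as its magnesium phenolate), which takes up a second methyl group to give the tertiary carbinol; the mild quench avoids acid-induced chroman formation.

**Step 6**
Reactants: 12 2-(3-hydroxy-3-methylbutyl)phenol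
Product: 13 4-bromo-2-(3-hydroxy-3-methylbutyl)phenol
Conditions: NBS (1.0 equiv), MeCN, −10 → 0 °C, dark
Reagents that add atoms: N-bromosuccinimide, O=C1CCC(=O)N1Br
Why: Electrophilic aromatic bromination of a 2-alkylphenol in a polar solvent goes para to the hydroxyl, and the neutral co-product leaves the tertiary alcohol untouched.

**Step 7**
Reactants: 13 4-bromo-2-(3-hydroxy-3-methylbutyl)phenol
Product: 14 4-[5-bromo-2-(methoxymethoxy)phenyl]-2-methylbutan-2-ol
Conditions: MOMCl (1.2 equiv), K2CO3 (2 equiv), acetone, 0 °C → rt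
Reagents that add atoms: chloromethyl methyl ether, COCCl
Why: K2CO3 deprotonates only the phenol, so the phenolate is O-alkylated chemoselectively (MOM protection) while the hindered, non-ionised tertiary alcohol stays free.

**Step 8**
Reactants: 14 4-[5-bromo-2-(methoxymethoxy)phenyl]-2-methylbutan-2-ol; 15 trimethylsilylacetylene
Product: 16 4-{2-(methoxymethoxy)-5-[(trimethylsilyl)ethynyl]phenyl}-2-methylbutan-2-ol
Conditions: PdCl2(PPh3)2 (3 mol %), CuI (5 mol %), Et3N–THF, 70 °C, sealed tube
Reagents that add atoms: none
Why: Sonogashira coupling (oxidative addition of the aryl bromide to zerovalent palladium, transmetalation from the copper acetylide, reductive elimination) forms the aryl–alkyne bond and tolerates the free tertiary alcohol, the MOM ether and the C–Si bond.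

**Step 9**
Reactants: 9 6-hydroxy-2,4-bis(methoxymethoxy)-3-(3-methylbut-2-en-1-yl)benzaldehyde; 16 4-{2-(methoxymethoxy)-5-[(trimethylsilyl)ethynyl]phenyl}-2-methylbutan-2-ol
Product: 17 3-[3-(3-hydroxy-3-methylbutyl)-4-(methoxymethoxy)phenyl]-5,7-bis(methoxymethoxy)-6-(3-methylbut-2-en-1-yl)-2-(trimethylsilyl)-4H-chromen-4-one
Conditions: [Cp*RhCl2]2 (2.5 mol %), Cu(OAc)2 (anhydrous, 2.1 equiv), NaOAc (0.5 equiv), PhMe, 100 °C, N2
Reagents that add atoms: none
Why: Proposed new method: the phenoxide of 9 binds Cp*Rh (trivalent rhodium), acetate-assisted cleavage of the formyl C–H bond gives a five-membered acyl rhodacycle, and alkyne 16 inserts into the Rh–acyl bond so that the acyl carbon (C4) bonds to the aryl-bearing alkyne carbon (C3) while rhodium takes the silyl-bearing carbon (C2). This orientation is expected because the bulky Me3Si group avoids the carbon at which the new C–C bond forms and an α-silyl vinyl–rhodium bond is stabilised, the same bias that places silicon next to the heteroatom in Larock-type annulations of aryl silyl alkynes. Ring C is then closed by C–O reductive elimination from the seven-membered oxarhodacycle (O1–C2 bond; overall an oxidative [4+2] annulation giving the six-membered pyranone), and Cu(OAc)2 returns monovalent rhodium to the trivalent state. The closest known reaction type is the rhodium-catalysed oxidative annulation of salicylaldehydes with diaryl, dialkyl or alkyl aryl alkynes to 2,3-disubstituted chromones, where an aryl group normally ends at C2; the silyl group is introduced here to override that preference. No stereocentre is formed. The step needs regioselective insertion (secured by the silyl group), chemoselectivity for the formyl C–H over the prenyl alkene and the tertiary alcohol (secured by phenoxide chelation and the neutral, silver-free, acetate-buffered catalyst), and a single ring A orientation, which is built into 9 because its only free phenol is the one para to the prenyl group.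

**Step 10**
Reactants: 17 the 2-trimethylsilyl isoflavone from step 9
Product: 18 3-[3-(3-hydroxy-3-methylbutyl)-4-(methoxymethoxy)phenyl]-5,7-bis(methoxymethoxy)-6-(3-methylbut-2-en-1-yl)-4H-chromen-4-one
Conditions: TBAF (1.5 equiv), AcOH (1.0 equiv), THF, 0 °C → rt
Reagents that add atoms: none
Why: Fluoride-induced protodesilylation cleaves the C2–Si bond because the departing C2 carbanion is stabilised by the ring oxygen of the vinylogous ester, and the acetic acid buffer supplies the proton and prevents base-induced opening of the pyranone.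

**Step 11**
Reactants: 18 tris-O-methoxymethyl coloratanin A
Product: 19 coloratanin A, 5,7-dihydroxy-3-[4-hydroxy-3-(3-hydroxy-3-methylbutyl)phenyl]-6-(3-methylbut-2-en-1-yl)-4H-chromen-4-one
Conditions: HCl (ca. 1 M, conc. aq. HCl diluted in MeOH), 0 °C → rt, monitored; NaHCO3 quench
Reagents that add atoms: none
Why: Acid-catalysed acetal exchange with methanol removes the three aryl MOM ethers (the chelated 5-O ether first), and dilute acid at or below room temperature should spare the prenyl alkene and the tertiary carbinol.

**Compound list**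
1 | resorcinol | Oc1cccc(O)c1 | starting material
2 | 1,3-bis(methoxymethoxy)benzene | COCOc1cccc(OCOC)c1 | intermediate
3 | prenyl bromide (1-bromo-3-methylbut-2-ene) | CC(C)=CCBr | starting material
4 | 2,6-bis(methoxymethoxy)phenyllithium | [Li]c1c(OCOC)cccc1OCOC | intermediate (not isolated)
5 | 1,3-bis(methoxymethoxy)-2-(3-methylbut-2-en-1-yl)benzene | COCOc1cccc(OCOC)c1CC=C(C)C | intermediate
6 | 2-[3,5-bis(methoxymethoxy)-4-(3-methylbut-2-en-1-yl)phenyl]-4,4,5,5-tetramethyl-1,3,2-dioxaborolane | COCOc1cc(B2OC(C)(C)C(C)(C)O2)cc(OCOC)c1CC=C(C)C | intermediate (not isolated)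
7 | 3,5-bis(methoxymethoxy)-4-(3-methylbut-2-en-1-yl)phenol | COCOc1cc(O)cc(OCOC)c1CC=C(C)C | intermediate
8 | 2-(hydroxymethyl)-3,5-bis(methoxymethoxy)-4-(3-methylbut-2-en-1-yl)phenol | COCOc1cc(O)c(CO)c(OCOC)c1CC=C(C)C | intermediate (not isolated)
9 | 6-hydroxy-2,4-bis(methoxymethoxy)-3-(3-methylbut-2-en-1-yl)benzaldehyde | COCOc1cc(O)c(C=O)c(OCOC)c1CC=C(C)C | intermediate
10 | 3,4-dihydrocoumarin | O=C1CCc2ccccc2O1 | starting material
11 | 4-(2-hydroxyphenyl)butan-2-one (formed as its magnesium phenolate) | CC(=O)CCc1ccccc1O | intermediate (not isolated)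
12 | 2-(3-hydroxy-3-methylbutyl)phenol | CC(C)(O)CCc1ccccc1O | intermediate
13 | 4-bromo-2-(3-hydroxy-3-methylbutyl)phenol | CC(C)(O)CCc1cc(Br)ccc1O | intermediate
14 | 4-[5-bromo-2-(methoxymethoxy)phenyl]-2-methylbutan-2-ol | COCOc1ccc(Br)cc1CCC(C)(C)O | intermediate
15 | trimethylsilylacetylene | C#C[Si](C)(C)C | starting material
16 | 4-{2-(methoxymethoxy)-5-[(trimethylsilyl)ethynyl]phenyl}-2-methylbutan-2-ol | C[Si](C)(C)C#Cc1ccc(OCOC)c(CCC(C)(C)O)c1 | intermediate
17 | 3-[3-(3-hydroxy-3-methylbutyl)-4-(methoxymethoxy)phenyl]-5,7-bis(methoxymethoxy)-6-(3-methylbut-2-en-1-yl)-2-(trimethylsilyl)-4H-chromen-4-one | COCOc1cc2oc([Si](C)(C)C)c(-c3ccc(OCOC)c(CCC(C)(C)O)c3)c(=O)c2c(OCOC)c1CC=C(C)C | intermediate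
18 | 3-[3-(3-hydroxy-3-methylbutyl)-4-(methoxymethoxy)phenyl]-5,7-bis(methoxymethoxy)-6-(3-methylbut-2-en-1-yl)-4H-chromen-4-one | COCOc1cc2occ(-c3ccc(OCOC)c(CCC(C)(C)O)c3)c(=O)c2c(OCOC)c1CC=C(C)C | intermediate
19 | coloratanin A | CC(C)=CCc1c(O)cc2occ(-c3ccc(O)c(CCC(C)(C)O)c3)c(=O)c2c1O | target

**Totals**
Total step count: 11. Longest linear sequence: 7 steps (steps 1–4 or 5–8, then 9–11).

**Steps most likely to fail**

1. Step 9 (proposed new method). The alkyne may insert in the reverse sense and deliver ring B to C2. The alkynyl silicon may also be transferred to copper, followed by oxidative alkyne dimerisation, or the acyl rhodium may lose CO. The fallback uses only known chemistry, sets out from 9 and 14, and returns at 18, bypassing 17 and step 10.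
   - Aldehyde 9 would be treated with MeMgBr (THF, 0 °C) to give the racemic carbinol 2-(1-hydroxyethyl)-3,5-bis(methoxymethoxy)-4-(3-methylbut-2-en-1-yl)phenol F1.
   - MnO2 in CH2Cl2 would oxidise it to the acetophenone 1-[6-hydroxy-2,4-bis(methoxymethoxy)-3-(3-methylbut-2-en-1-yl)phenyl]ethan-1-one F2.
   - Heating with N,N-dimethylformamide dimethyl acetal would give the enaminone (E)-3-(dimethylamino)-1-[6-hydroxy-2,4-bis(methoxymethoxy)-3-(3-methylbut-2-en-1-yl)phenyl]prop-2-en-1-one F3.
   - Brief exposure to I2/pyridine in CHCl3 at 0 °C would close ring C to 3-iodo-5,7-bis(methoxymethoxy)-6-(3-methylbut-2-en-1-yl)-4H-chromen-4-one F4.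
   - In parallel, bromide 14 would undergo Miyaura borylation (B2pin2, PdCl2(dppf), KOAc, dioxane, 80 °C) to the boronate 4-[2-(methoxymethoxy)-5-(4,4,5,5-tetramethyl-1,3,2-dioxaborolan-2-yl)phenyl]-2-methylbutan-2-ol F5.
   - Suzuki coupling of F4 with F5 (Pd(PPh3)4, aq. K2CO3, DME, 80 °C) should give 18 with ring B unambiguously at C3.

2. Step 3. The prenyl alkene may compete under iridium catalysis (hydroboration by pinacolborane, vinylic or allylic borylation, alkene migration), eroding the clean C5 functionalisation. The fallback installs the oxygen before the alkene, sets out from 2 and returns at 7.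
   - Borylation of 2 under the same iridium conditions should give 2-[3,5-bis(methoxymethoxy)phenyl]-4,4,5,5-tetramethyl-1,3,2-dioxaborolane F6 (only C5 is unhindered).
   - Basic peroxide would convert it to 3,5-bis(methoxymethoxy)phenol F7.
   - Silylation (i-Pr3SiCl, imidazole, DMF) would give [3,5-bis(methoxymethoxy)phenoxy]tri(propan-2-yl)silane F8.
   - n-BuLi in THF at 0 °C would metalate between the two MOM ethers to give 2,6-bis(methoxymethoxy)-4-[tri(propan-2-yl)silyloxy]phenyllithium F9.
   - Alkylation with 3 would give [3,5-bis(methoxymethoxy)-4-(3-methylbut-2-en-1-yl)phenoxy]tri(propan-2-yl)silane F10, and TBAF in THF would release phenol 7.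

3. Step 11. Under protic acid the prenyl group may cyclise onto the freed 5- or 7-hydroxyl, or the tertiary carbinol may ionise and close a chroman onto the 4'-phenol or be methanolysed. The fallback replaces protic hydrolysis by aprotic silyl transfer, sets out from 18 and returns at 19.
   - TMSOTf with 2,2'-bipyridyl in CH2Cl2 at 0 °C should convert the three aryl MOM ethers directly into silyl ethers and silylate the carbinol, giving 5,7-bis(trimethylsilyloxy)-3-[4-(trimethylsilyloxy)-3-(3-methyl-3-(trimethylsilyloxy)butyl)phenyl]-6-(3-methylbut-2-en-1-yl)-4H-chromen-4-one F11.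
   - Buffered fluoride (TBAF/AcOH, THF, 0 °C) would then release 19 without a strong acid being present at any point.

**Further compounds**
F1 | step 9 | 2-(1-hydroxyethyl)-3,5-bis(methoxymethoxy)-4-(3-methylbut-2-en-1-yl)phenol (racemic) | CC(O)c1c(O)cc(OCOC)c(CC=C(C)C)c1OCOC
F2 | step 9 | 1-[6-hydroxy-2,4-bis(methoxymethoxy)-3-(3-methylbut-2-en-1-yl)phenyl]ethan-1-one | CC(=O)c1c(O)cc(OCOC)c(CC=C(C)C)c1OCOC
F3 | step 9 | (E)-3-(dimethylamino)-1-[6-hydroxy-2,4-bis(methoxymethoxy)-3-(3-methylbut-2-en-1-yl)phenyl]prop-2-en-1-one | CN(C)/C=C/C(=O)c1c(O)cc(OCOC)c(CC=C(C)C)c1OCOC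
F4 | step 9 | 3-iodo-5,7-bis(methoxymethoxy)-6-(3-methylbut-2-en-1-yl)-4H-chromen-4-one | COCOc1cc2occ(I)c(=O)c2c(OCOC)c1CC=C(C)C
F5 | step 9 | 4-[2-(methoxymethoxy)-5-(4,4,5,5-tetramethyl-1,3,2-dioxaborolan-2-yl)phenyl]-2-methylbutan-2-ol | COCOc1ccc(B2OC(C)(C)C(C)(C)O2)cc1CCC(C)(C)O
F6 | step 3 | 2-[3,5-bis(methoxymethoxy)phenyl]-4,4,5,5-tetramethyl-1,3,2-dioxaborolane | COCOc1cc(OCOC)cc(B2OC(C)(C)C(C)(C)O2)c1
F7 | step 3 | 3,5-bis(methoxymethoxy)phenol | COCOc1cc(O)cc(OCOC)c1
F8 | step 3 | [3,5-bis(methoxymethoxy)phenoxy]tri(propan-2-yl)silane | COCOc1cc(O[Si](C(C)C)(C(C)C)C(C)C)cc(OCOC)c1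
F9 | step 3 | 2,6-bis(methoxymethoxy)-4-[tri(propan-2-yl)silyloxy]phenyllithium | [Li]c1c(OCOC)cc(O[Si](C(C)C)(C(C)C)C(C)C)cc1OCOC
F10 | step 3 | [3,5-bis(methoxymethoxy)-4-(3-methylbut-2-en-1-yl)phenoxy]tri(propan-2-yl)silane | COCOc1cc(O[Si](C(C)C)(C(C)C)C(C)C)cc(OCOC)c1CC=C(C)C
F11 | step 11 | 5,7-bis(trimethylsilyloxy)-3-[4-(trimethylsilyloxy)-3-(3-methyl-3-(trimethylsilyloxy)butyl)phenyl]-6-(3-methylbut-2-en-1-yl)-4H-chromen-4-one | CC(C)=CCc1c(O[Si](C)(C)C)cc2occ(-c3ccc(O[Si](C)(C)C)c(CCC(C)(C)O[Si](C)(C)C)c3)c(=O)c2c1O[Si](C)(C)C
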